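**Retrosynthetic overview**

1. The target is reached from its 15‑alcohol by a final selective oxidation; the 19‑acetate comes from a C19 methyl ester, the 7α‑hydroxy‑8(17)‑ene from a 7α,8α‑epoxide, and C12–C13 from a B‑alkyl Suzuki coupling of a C9 vinyl group with (Z)‑3‑iodobut‑2‑en‑1‑ol.
2. Ring A is closed at C2–C3 by an SmI2 6‑endo ketyl–acrylate cyclization of a 2,3‑seco aldehyde–acrylate; the C18 methyl then enters by alkylation of the C19 ester enolate.
3. Enabling feature: in ring A the oxygen on C2 and the oxidised carbon C19 on C4 form the 1,4‑dioxygenated chain O–C2–C3–C4–C19(O). At the aldehyde and ester levels C2 is a carbonyl carbon and C3 the β‑carbon of the acrylate C3=C4–C19O2Me, two electrophilic carbons that join once C2 is reversed to a ketyl, and C4 stays enolisable.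
4. Ring B and C3, C4, C17, C19 are the ten carbons of (R)‑carvone (ring = C5–C10, ring methyl = C17, isopropenyl = C4(=C3H2)–C19); C10 is built by double α′‑alkylation, C9 by Wharton transposition and anti‑SN2′ vinylation.
5. Ring order: ring B is taken preformed from the chiral pool; ring A is closed in the key step.

Key step: step 13

Remark: labdane numbering is used throughout (ring A = C1–C5, C10; ring B = C5–C10; β = face of the C10 methyl), and centres that are formed as epimer mixtures and erased in the next step (C10 in 5, C4 in 18) are drawn as the expected major epimer.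

**Route**

Step 1
Reactants: 1 (R)-(−)-carvone
Product: 2 (R)-10-hydroxycarvone
Conditions: SeO2 (0.3 equiv), t-BuOOH (3 equiv), CH2Cl2, 0 °C → rt
Reagents that add atoms: tert-butyl hydroperoxide, CC(C)(C)OO
Why: SeO2‑catalysed allylic oxidation (ene reaction then 2,3‑sigmatropic shift) should attack only the electron‑rich isopropenyl group at its methyl, the enone alkene being deactivated, and touches no stereocentre.

Step 2
Reactants: 2 (R)-10-hydroxycarvone
Product: 3 TBS ether of 2
Conditions: TBSCl, imidazole, DMF, rt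
Reagents that add atoms: tert-butyldimethylsilyl chloride, CC(C)(C)[Si](C)(C)Cl
Why: Standard silylation of a primary allylic alcohol masks the future C19 oxygen against the strong bases and nucleophiles of steps 3–8.

Step 3
Reactants: 3 TBS ether of 2
Product: 5 C10-methyl enone (methyl trans to the C5 side chain), via lithium dienolate 4 (not isolated)
Conditions: LiN(iPr)2, THF, −78 °C; then MeI, −78 → −20 °C
Reagents that add atoms: iodomethane, CI; LiN(iPr)2, [Li]N(C(C)C)C(C)C (lithium of intermediate 4 only)
Why: Kinetic α′‑deprotonation of the enone and enolate alkylation should install the future C20 methyl; the new centre is re‑enolised in step 4, so its configuration is irrelevant.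

Step 4
Reactants: 5 C10-methyl enone
Product: 7 quaternary enone (10β-methyl and 10α-CH2CO2t-Bu), via lithium enolate 6 (not isolated)
Conditions: LiN(iPr)2, THF, −78 → −20 °C; then BrCH2CO2t-Bu, DMPU, −78 → 0 °C
Reagents that add atoms: tert-butyl bromoacetate, BrCC(=O)OC(C)(C)C; LiN(iPr)2, [Li]N(C(C)C)C(C)C (lithium of intermediate 6 only)
Why: Alkylation of the tetrasubstituted enolate should occur anti to the adjacent C5 side chain, setting quaternary C10 with the methyl cis to that side chain and the C1–C2 arm trans to it.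

Step 5
Reactants: 7 quaternary enone
Product: 8 7α,8α-epoxy ketone
Conditions: 30% H2O2, NaOH (aq.), MeOH, 0 °C
Reagents that add atoms: hydrogen peroxide, OO
Why: Weitz–Scheffer nucleophilic epoxidation should proceed by axial attack of hydroperoxide at C7 trans to the C5 side chain, as with carvone itself, fixing the epoxide on the α face while the electron‑rich side‑chain alkene is untouched.

Step 6
Reactants: 8 7α,8α-epoxy ketone
Product: 9 transposed allylic alcohol (7α-OH and C8=C9)
Conditions: N2H4·H2O, AcOH (cat.), MeOH, 0 °C → rt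
Reagents that add atoms: none
Why: Wharton transposition (epoxy hydrazone fragmentation with loss of N2) should move the oxygen to C7 with retention of the epoxide C7–O configuration and leave C9 as the alkene CH.

Step 7
Reactants: 9 transposed allylic alcohol
Product: 10 7α-picolinate
Conditions: picolinic acid, DCC, DMAP (cat.), CH2Cl2, rt
Reagents that add atoms: picolinic acid, OC(=O)c1ccccn1
Why: Steglich esterification installs the chelating picolinoxy leaving group needed for a γ‑selective substitution.

Step 8
Reactants: 10 7α-picolinate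
Product: 11 9β-vinyl Δ7 tert-butyl ester
Conditions: CH2=CHMgBr (3 equiv), CuBr·SMe2 (1.5 equiv), THF, −40 → 0 °C
Reagents that add atoms: vinylmagnesium bromide CH2=CHMgBr, C=C[Mg]Br
Why: Copper‑mediated anti‑SN2′ allylic substitution of the magnesium‑chelated picolinate should deliver vinyl to the alkene terminus C9 on the face opposite to the 7α C–O bond, setting the 9β centre by 1,3‑chirality transfer and regenerating the C7=C8(CH3) alkene.

Step 9
Reactants: 11 9β-vinyl Δ7 tert-butyl ester
Product: 13 diol (C2–OH and allylic C19–OH), via silyl ether alcohol 12 (not isolated)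
Conditions: LiAlH4, THF, 0 °C → rt; Na2SO4·10H2O quench, filter; then Bu4NF, THF, rt
Reagents that add atoms: none
Why: Hydride reduction of the ester to the C2 primary alcohol followed by fluoride desilylation of the crude product should expose both hydroxyls without affecting the three alkenes.

Step 10
Reactants: 13 diol
Product: 14 hydroxy enal (C19 aldehyde)
Conditions: MnO2 (activated, excess), CH2Cl2, rt
Reagents that add atoms: none
Why: MnO2 oxidises only the allylic alcohol, which differentiates C19 from the saturated C2 alcohol.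

Step 11
Reactants: 14 hydroxy enal
Product: 16 hydroxy methyl acrylate, via hydroxy acrylic acid 15 (not isolated)
Conditions: NaClO2, NaH2PO4, 2-methyl-2-butene, t-BuOH/H2O, 0 °C → rt; then Me3SiCHN2, PhMe/MeOH, 0 °C
Reagents that add atoms: sodium chlorite NaClO2, [Na+].[O-]Cl=O; (trimethylsilyl)diazomethane, C[Si](C)(C)C=[N+]=[N-]
Why: Pinnick oxidation of the 2‑substituted acrolein (the scavenger protects the alkenes from HOCl) and diazomethane‑type esterification should give the acrylate without touching the primary alcohol.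

Step 12
Reactants: 16 hydroxy methyl acrylate
Product: 17 2,3-seco aldehyde–acrylate
Conditions: Dess–Martin periodinane, NaHCO3, CH2Cl2, 0 °C → rt
Reagents that add atoms: none
Why: Buffered Dess–Martin oxidation converts the C2 alcohol into the aldehyde under non‑epimerising, non‑isomerising conditions.

Step 13
Reactants: 17 2,3-seco aldehyde–acrylate
Product: 18 methyl 2α-hydroxy-13,14,15,16,18-pentanorlabda-7,11-dien-19-oate
Conditions: SmI2 (2.5 equiv, 0.1 M in THF), t-BuOH (3 equiv), THF (high dilution), −78 → 0 °C, no HMPA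
Reagents that add atoms: none
Why: SmI2 should reduce the aldehyde to a samarium ketyl radical at C2 (polarity reversal of the carbonyl carbon), which adds to the unsubstituted β‑carbon C3 of the acrylate; the α‑ester radical at C4 is then reduced by a second SmI2 to the samarium enolate and protonated by t-BuOH. The closest known reaction types are the SmI2 ketyl–olefin cyclization and the SmI2 coupling of aldehydes with methacrylates. Ring A closes in the 6‑endo‑trig mode, imposed by the attachment of the tether to the α‑carbon of the acrylate, since 5‑exo attack would have to occur at the fully substituted and polarity‑mismatched C4. The new C2 centre should be controlled by a chair transition state on the trans‑diequatorial C5 and C10 arms, in which the bulky O–SmI2 group lies equatorial (2α) to avoid a 1,3‑diaxial clash with the C10 methyl; the trans ring fusion follows from the preset C5 and C10 centres, and C4 is re‑set in step 14. The step needs chemoselectivity for the aldehyde over the acrylate and for the acrylate over the C9 vinyl group, which the faster reduction of the aldehyde, the match of the nucleophilic ketyl with the electron‑poor alkene and the omission of HMPA should secure.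

Step 14
Reactants: 18 methyl 2α-hydroxy-13,14,15,16,18-pentanorlabda-7,11-dien-19-oate
Product: 20 methyl 2α-hydroxy-13,14,15,16-tetranorlabda-7,11-dien-19-oate, via dilithium alkoxide enolate 19 (not isolated)
Conditions: LiN(iPr)2 (2.5 equiv), THF/DMPU, −78 → −30 °C; then MeI (1.2 equiv), −78 → −40 °C
Reagents that add atoms: iodomethane, CI; LiN(iPr)2, [Li]N(C(C)C)C(C)C (lithium of intermediate 19 only)
Why: C‑alkylation of the ester enolate of a hydroxy‑ester dianion (the lithium alkoxide is far less nucleophilic at low temperature) should bring MeI in from the equatorial α face, away from the axial C10 methyl, giving the 4α‑methyl/4β‑ester quaternary centre.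

Step 15
Reactants: 20 methyl 2α-hydroxy-13,14,15,16-tetranorlabda-7,11-dien-19-oate
Product: 21 methyl 7α,8α-epoxy-2α-hydroxy-13,14,15,16-tetranorlabd-11-en-19-oate
Conditions: mCPBA (1.05 equiv), NaHCO3, CH2Cl2, 0 °C
Reagents that add atoms: 3-chloroperoxybenzoic acid, OOC(=O)c1cccc(Cl)c1
Why: Prilezhaev epoxidation should select the trisubstituted ring alkene over the monosubstituted vinyl group and attack the α face, opposite to the axial C10 methyl.

Step 16
Reactants: 22 but-2-yn-1-ol
Product: 24 (Z)-3-iodobut-2-en-1-ol, via sodium alkenylalanate 23 (not isolated)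
Conditions: NaAlH2(OCH2CH2OMe)2, THF, 0 °C → rt; then I2, THF, −78 → 0 °C
Reagents that add atoms: iodine, II; NaAlH2(OCH2CH2OMe)2, [Na+].[AlH2-](OCCOC)OCCOC (aluminate unit of intermediate 23 only)
Why: Hydroxyl‑directed trans‑hydroalumination places aluminium on C3 in a five‑membered alanate, and iodinolysis with retention should give the Z vinyl iodide.

Step 17
Reactants: 21 methyl 7α,8α-epoxy-2α-hydroxy-13,14,15,16-tetranorlabd-11-en-19-oate; 24 (Z)-3-iodobut-2-en-1-ol
Product: 26 methyl (13Z)-7α,8α-epoxy-2α,15-dihydroxylabd-13-en-19-oate, via B-alkyl-9-BBN 25 (not isolated)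
Conditions: 9-BBN (2.5 equiv), THF, rt; then 24, PdCl2(dppf) (5 mol%), AsPh3, Cs2CO3, DMF/H2O, rt
Reagents that add atoms: 9-borabicyclo[3.3.1]nonane, B1C2CCCC1CCC2 (boron unit of intermediate 25 only)
Why: 9-BBN should hydroborate only the vinyl group at its terminus (the ring alkene is masked as the epoxide), and the B‑alkyl Suzuki–Miyaura coupling proceeds with retention of the vinyl iodide geometry, fixing the 13Z alkene.

Step 18
Reactants: 26 methyl (13Z)-7α,8α-epoxy-2α,15-dihydroxylabd-13-en-19-oate
Product: 27 methyl (13Z)-2α,7α,15-trihydroxylabda-8(17),13-dien-19-oate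
Conditions: Al(Oi-Pr)3 (4 equiv), PhMe, reflux
Reagents that add atoms: none
Why: Al(Oi-Pr)3‑promoted isomerisation of a trisubstituted epoxide to an allylic alcohol should keep the oxygen on C7 (7α retained) while a proton is removed from the accessible C17 methyl in a cyclic syn‑elimination, giving the exocyclic 8(17)‑alkene.

Step 19
Reactants: 27 methyl (13Z)-2α,7α,15-trihydroxylabda-8(17),13-dien-19-oate
Product: 28 methyl (13Z)-2α,7α,15-tris(tert-butyldimethylsilyloxy)labda-8(17),13-dien-19-oate
Conditions: TBSOTf (4 equiv), 2,6-lutidine, CH2Cl2, −78 → 0 °C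
Reagents that add atoms: tert-butyldimethylsilyl triflate, CC(C)(C)[Si](C)(C)OS(=O)(=O)C(F)(F)F
Why: Exhaustive silylation protects all three hydroxyls so that C19 can be reduced and acetylated unambiguously.

Step 20
Reactants: 28 methyl (13Z)-2α,7α,15-tris(tert-butyldimethylsilyloxy)labda-8(17),13-dien-19-oate
Product: 29 (13Z)-2α,7α,15-tris(tert-butyldimethylsilyloxy)labda-8(17),13-dien-19-ol
Conditions: LiAlH4, THF, 0 → 40 °C
Reagents that add atoms: none
Why: LiAlH4 reduces the hindered axial ester to the neopentyl alcohol, and silyl ethers and alkenes are inert.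

Step 21
Reactants: 29 (13Z)-2α,7α,15-tris(tert-butyldimethylsilyloxy)labda-8(17),13-dien-19-ol
Product: 30 (13Z)-19-acetoxy-2α,7α,15-tris(tert-butyldimethylsilyloxy)labda-8(17),13-diene
Conditions: Ac2O, pyridine, DMAP (cat.), CH2Cl2, rt
Reagents that add atoms: acetic anhydride, CC(=O)OC(C)=O
Why: DMAP‑catalysed acetylation of the only free hydroxyl installs the 19‑acetate.

Step 22
Reactants: 30 (13Z)-19-acetoxy-2α,7α,15-tris(tert-butyldimethylsilyloxy)labda-8(17),13-diene
Product: 31 (13Z)-19-acetoxylabda-8(17),13-diene-2α,7α,15-triol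
Conditions: HF·pyridine, pyridine, THF, 0 °C → rt
Reagents that add atoms: none
Why: Buffered fluoride desilylation removes the three TBS groups and should leave the primary acetate and both alkenes intact.

Step 23
Reactants: 31 (13Z)-19-acetoxylabda-8(17),13-diene-2α,7α,15-triol
Product: 32 (13Z)-19-acetoxy-2α,7α-dihydroxylabda-8(17),13-dien-15-al (CNP0249702.2)
Conditions: TEMPO (0.1 equiv), PhI(OAc)2 (1.1 equiv), CH2Cl2, rt
Reagents that add atoms: none
Why: The oxoammonium‑mediated TEMPO/PhI(OAc)2 oxidation is selective for the primary allylic alcohol over the two secondary alcohols and should give the enal without Z to E isomerisation.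

**Compound list**

1 | (R)-(−)-carvone, (5R)-2-methyl-5-(prop-1-en-2-yl)cyclohex-2-en-1-one | CC1=CC[C@@H](C(C)=C)CC1=O | starting material
2 | (R)-10-hydroxycarvone, (5R)-5-(3-hydroxyprop-1-en-2-yl)-2-methylcyclohex-2-en-1-one | CC1=CC[C@@H](C(CO)=C)CC1=O | intermediate
3 | TBS ether of 2 | CC1=CC[C@@H](C(CO[Si](C)(C)C(C)(C)C)=C)CC1=O | intermediate
4 | lithium dienolate of 3 (O–Li on C9, C9=C10) | CC1=CC[C@@H](C(CO[Si](C)(C)C(C)(C)C)=C)C=C1O[Li] | intermediate (not isolated)
5 | C10-methyl enone: 3 with a methyl on C10 trans to the C5 side chain (major epimer) | CC1=CC[C@@H](C(CO[Si](C)(C)C(C)(C)C)=C)[C@H](C)C1=O | intermediate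
6 | lithium enolate of 5 (tetrasubstituted C9=C10) | CC1=CC[C@@H](C(CO[Si](C)(C)C(C)(C)C)=C)C(C)=C1O[Li] | intermediate (not isolated)
7 | quaternary enone: 9-oxo-Δ7 ring B with 10β-CH3, 10α-CH2CO2t-Bu and 5-(3-TBSO-prop-1-en-2-yl), 5αH | CC1=CC[C@@H](C(CO[Si](C)(C)C(C)(C)C)=C)[C@](C)(CC(=O)OC(C)(C)C)C1=O | intermediate
8 | 7α,8α-epoxy ketone of 7 | C[C@@]12O[C@@H]1C[C@@H](C(CO[Si](C)(C)C(C)(C)C)=C)[C@](C)(CC(=O)OC(C)(C)C)C2=O | intermediate
9 | transposed allylic alcohol: 7α-OH, C8(CH3)=C9H, other groups as in 7 | CC1=C[C@@](C)(CC(=O)OC(C)(C)C)[C@H](C(CO[Si](C)(C)C(C)(C)C)=C)C[C@H]1O | intermediate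
10 | 7α-picolinate of 9 | CC1=C[C@@](C)(CC(=O)OC(C)(C)C)[C@H](C(CO[Si](C)(C)C(C)(C)C)=C)C[C@H]1OC(=O)c2ccccn2 | intermediate
11 | 9β-vinyl Δ7 tert-butyl ester: C7=C8(CH3), 9αH, 10β-CH3, 10α-CH2CO2t-Bu, 5-(3-TBSO-prop-1-en-2-yl) | CC1=CC[C@@H](C(CO[Si](C)(C)C(C)(C)C)=C)[C@](C)(CC(=O)OC(C)(C)C)[C@H]1C=C | intermediate
12 | silyl ether alcohol: 11 with CH2CH2OH in place of CH2CO2t-Bu | CC1=CC[C@@H](C(CO[Si](C)(C)C(C)(C)C)=C)[C@](C)(CCO)[C@H]1C=C | intermediate (not isolated)
13 | diol: 12 without the TBS group | CC1=CC[C@@H](C(CO)=C)[C@](C)(CCO)[C@H]1C=C | intermediate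
14 | hydroxy enal: 13 with the allylic CH2OH oxidised to CHO | CC1=CC[C@@H](C(C=O)=C)[C@](C)(CCO)[C@H]1C=C | intermediate
15 | hydroxy acrylic acid | CC1=CC[C@@H](C(C(=O)O)=C)[C@](C)(CCO)[C@H]1C=C | intermediate (not isolated)
16 | hydroxy methyl acrylate | CC1=CC[C@@H](C(C(=O)OC)=C)[C@](C)(CCO)[C@H]1C=C | intermediate
17 | 2,3-seco aldehyde–acrylate: 16 with CH2CHO on C10 | CC1=CC[C@@H](C(C(=O)OC)=C)[C@](C)(CC=O)[C@H]1C=C | intermediate
18 | methyl 2α-hydroxy-13,14,15,16,18-pentanorlabda-7,11-dien-19-oate (4β-ester drawn) | CC1=CC[C@H]2[C@@H](C(=O)OC)C[C@H](O)C[C@]2(C)[C@H]1C=C | intermediate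
19 | dilithium alkoxide ester enolate of 18 | CC1=CC[C@H]2C(=C(OC)O[Li])C[C@H](O[Li])C[C@]2(C)[C@H]1C=C | intermediate (not isolated)
20 | methyl 2α-hydroxy-13,14,15,16-tetranorlabda-7,11-dien-19-oate | CC1=CC[C@H]2[C@@](C)(C(=O)OC)C[C@H](O)C[C@]2(C)[C@H]1C=C | intermediate
21 | methyl 7α,8α-epoxy-2α-hydroxy-13,14,15,16-tetranorlabd-11-en-19-oate | C[C@@]12O[C@@H]1C[C@H]3[C@@](C)(C(=O)OC)C[C@H](O)C[C@]3(C)[C@H]2C=C | intermediate
22 | but-2-yn-1-ol | CC#CCO | starting material
23 | sodium alkenylalanate (five-membered oxa-aluminacycle from 22) | [Na+].CC1=CCO[Al-]1(OCCOC)OCCOC | intermediate (not isolated)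
24 | (Z)-3-iodobut-2-en-1-ol | I/C(C)=C\CO | intermediate
25 | B-alkyl-9-BBN of 21 (boron on C12) | C[C@@]12O[C@@H]1C[C@H]3[C@@](C)(C(=O)OC)C[C@H](O)C[C@]3(C)[C@H]2CCB4C5CCCC4CCC5 | intermediate (not isolated)
26 | methyl (13Z)-7α,8α-epoxy-2α,15-dihydroxylabd-13-en-19-oate | C[C@@]12O[C@@H]1C[C@H]3[C@@](C)(C(=O)OC)C[C@H](O)C[C@]3(C)[C@H]2CC/C(C)=C\CO | intermediate
27 | methyl (13Z)-2α,7α,15-trihydroxylabda-8(17),13-dien-19-oate | C=C1[C@H](O)C[C@H]2[C@@](C)(C(=O)OC)C[C@H](O)C[C@]2(C)[C@H]1CC/C(C)=C\CO | intermediate
28 | methyl (13Z)-2α,7α,15-tris(tert-butyldimethylsilyloxy)labda-8(17),13-dien-19-oate | C=C1[C@H](O[Si](C)(C)C(C)(C)C)C[C@H]2[C@@](C)(C(=O)OC)C[C@H](O[Si](C)(C)C(C)(C)C)C[C@]2(C)[C@H]1CC/C(C)=C\CO[Si](C)(C)C(C)(C)C | intermediate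
29 | (13Z)-2α,7α,15-tris(tert-butyldimethylsilyloxy)labda-8(17),13-dien-19-ol | C=C1[C@H](O[Si](C)(C)C(C)(C)C)C[C@H]2[C@@](C)(CO)C[C@H](O[Si](C)(C)C(C)(C)C)C[C@]2(C)[C@H]1CC/C(C)=C\CO[Si](C)(C)C(C)(C)C | intermediate
30 | (13Z)-19-acetoxy-2α,7α,15-tris(tert-butyldimethylsilyloxy)labda-8(17),13-diene | C=C1[C@H](O[Si](C)(C)C(C)(C)C)C[C@H]2[C@@](C)(COC(C)=O)C[C@H](O[Si](C)(C)C(C)(C)C)C[C@]2(C)[C@H]1CC/C(C)=C\CO[Si](C)(C)C(C)(C)C | intermediate
31 | (13Z)-19-acetoxylabda-8(17),13-diene-2α,7α,15-triol | C=C1[C@H](O)C[C@H]2[C@@](C)(COC(C)=O)C[C@H](O)C[C@]2(C)[C@H]1CC/C(C)=C\CO | intermediate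
32 | (13Z)-19-acetoxy-2α,7α-dihydroxylabda-8(17),13-dien-15-al (CNP0249702.2) | C=C1[C@H](O)C[C@H]2[C@@](C)(COC(C)=O)C[C@H](O)C[C@]2(C)[C@H]1CC/C(C)=C\C=O | target

**Step count and risks**

Total step count: 23. Longest linear sequence: 22 steps (steps 1–15 and 17–23, from (R)-carvone).

The three steps most likely to fail:

Step 13. The ketyl may be reduced further or dimerise before it cyclises, or it may attack the C9 vinyl group in a 5‑exo mode. The fallback replaces the radical closure by a polar one that forms the same C2–C3 bond. It sets out from 17: an intramolecular Stetter reaction (3-benzyl-5-(2-hydroxyethyl)-4-methylthiazolium chloride, Et3N, dioxane, 80 °C) should give the 2‑oxo ester F1. Because hydride reagents are expected to attack this ketone from the α face and give the axial alcohol, the ketone would be reduced with a ketoreductase (alcohol dehydrogenase, NADPH recycled with glucose and glucose dehydrogenase, buffer/DMSO) chosen for the equatorial alcohol, to give the 4‑epimeric hydroxy ester F2. Under the conditions of step 14, F2 gives the same enolate and comes back to the route at 20.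

Step 8. Attack at C9, next to the quaternary C10, may be slow, so that direct substitution at C7 or loss of facial control competes. The fallback builds the C9 vinyl group by one‑carbon homologation of the ketone and bypasses steps 5–8. It sets out from 7: dimethylsulfonium methylide (Me3SI, n-BuLi, THF, −10 °C) should add to the carbonyl from the α face to give the spiro vinyl epoxide F3. A Meinwald rearrangement (MgBr2·OEt2, Et2O) with hydride shift anti to the departing β oxygen should give the β,γ‑unsaturated 9β‑aldehyde F4, which is also the equatorial, thermodynamically preferred epimer. Wittig methylenation (Ph3PCH3Br, KOt-Bu, THF, 0 °C) comes back to the route at 11.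

Step 6. Hydrazone formation at the neopentyl ketone may be slow, so that opening of the epoxide by hydrazine or over‑reduction competes. The fallback is a radical epoxide fragmentation and sets out from 8: NaBH4 (MeOH, 0 °C) should reduce the ketone to the epoxy alcohol F5, whose carbinol configuration is of no consequence. 1,1′-Thiocarbonyldiimidazole (DMAP, CH2Cl2) converts it into the thiocarbonylimidazolide F6. Bu3SnH with AIBN (PhMe, 90 °C) generates the C9 radical, which opens the epoxide at C8–O; the oxygen stays on C7 with its α configuration, and the route is rejoined at 9.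

**Further compounds**

F1 | step 13 | methyl 2-oxo-13,14,15,16,18-pentanorlabda-7,11-dien-19-oate (4α-ester) | CC1=CC[C@H]2[C@H](C(=O)OC)CC(=O)C[C@]2(C)[C@H]1C=C
F2 | step 13 | methyl 2α-hydroxy-13,14,15,16,18-pentanorlabda-7,11-dien-19-oate, 4α-ester (C4 epimer of 18) | CC1=CC[C@H]2[C@H](C(=O)OC)C[C@H](O)C[C@]2(C)[C@H]1C=C
F3 | step 8 | spiro vinyl epoxide from 7 (epoxide CH2 on the α face of C9) | CC1=CC[C@@H](C(CO[Si](C)(C)C(C)(C)C)=C)[C@](C)(CC(=O)OC(C)(C)C)[C@]12CO2
F4 | step 8 | 9β-formyl Δ7 tert-butyl ester | CC1=CC[C@@H](C(CO[Si](C)(C)C(C)(C)C)=C)[C@](C)(CC(=O)OC(C)(C)C)[C@H]1C=O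
F5 | step 6 | 7α,8α-epoxy-9β-alcohol from 8 | C[C@@]12O[C@@H]1C[C@@H](C(CO[Si](C)(C)C(C)(C)C)=C)[C@](C)(CC(=O)OC(C)(C)C)[C@H]2O
F6 | step 6 | O-(imidazol-1-ylthiocarbonyl) derivative of F5 | C[C@@]12O[C@@H]1C[C@@H](C(CO[Si](C)(C)C(C)(C)C)=C)[C@](C)(CC(=O)OC(C)(C)C)[C@H]2OC(=S)n3ccnc3
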